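You asked for a quick number on cedar against alder, with a hunch that the gentle flask is the safe one. Start from a ratio: at its last reading the delta run holds 0.361 of Ji per unit of Qa gone. That overall selectivity, Ji divided by one minus the fraction of Qa left, is what I would carry. The epsilon run reads 0.333, but with only 46.6 % of its Qa gone. At a like conversion, 51.3 %, the delta reading is 0.380, higher than epsilon's, so these readings lean towards a larger ratio in the warmer run, and I use each run's ratio for the flask nearer its temperature.

| setting | epsilon | delta | cedar | alder |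
|---|---|---|---|---|
| Qa | 1.9 M | 1.9 M | 2.7 M | 1.5 M |
| temperature | 20 °C | 40 °C |  |  |
| remark | run made earlier | run made earlier | at 25 °C until 15 min, from then on at 55 °C | at 25 °C throughout |
| time |  |  | 50 min | 50 min |

| run | time / min | Ji / % | Qa / % |
|---|---|---|---|
| epsilon | 2.00 | 3.6 | 98.6 |
| epsilon | 5.00 | 3.6 | 92.8 |
| epsilon | 10.0 | 3.5 | 84.3 |
| epsilon | 15.0 | 7.8 | 79.8 |
| epsilon | 20.0 | 11.2 | 73.6 |
| epsilon | 30.0 | 13.2 | 61.3 |
| epsilon | 40.0 | 15.5 | 53.4 |
| delta | 1.00 | 7.6 | 87.6 |
| delta | 2.50 | 12.8 | 71.1 |
| delta | 5.00 | 19.5 | 48.7 |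
| delta | 8.00 | 26.4 | 32.8 |
| delta | 10.0 | 29.4 | 24.4 |
| delta | 15.0 | 32.9 | 12.2 |
| delta | 20.0 | 33.7 | 6.7 |

(readings scatter by 1 percentage point)

- the winner by amount of Ji, in percent of the Qa charged; "neither" if no more than 2 percentage points parts them (cedar / alder / neither)
- how much Ji is there at the end, in percent of the Qa charged: cedar
- how much Ji is there at the end, in percent of the Qa charged: alder



So reckon the fraction left, not the fraction made. Taking Qa as roughly first order, the last readings give 0.0157 min⁻¹ in epsilon and 0.135 min⁻¹ in delta. The square root of the square root of their ratio carries epsilon to 25 °C, at 0.0269 min⁻¹. Alder then keeps 26.1 % of its Qa, which at epsilon's ratio gives 24.6 % of Ji. Cedar, using delta's rate as a floor for its hot stretch, keeps 0.590 %, which at delta's ratio gives 35.9 %. Ji does not fall late in delta, going from 32.9 % to 33.7 %. I therefore commit to cedar, ahead by 11 percentage points, more than the margin, though neither run tried another charge.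

The forecast chose alder, with 21 % for cedar and 26 % for alder, since the hot stretch “may destroy much of the Ji”.

The flasks give cedar, with 33.4 % against 25.2 % for alder.

    2 Qa → Yx (k = 0.00408 L mol⁻¹ min⁻¹, Ea = 83.0 kJ mol⁻¹)
    Qa → Ji (k = 0.0136 min⁻¹, Ea = 89.0 kJ mol⁻¹)
    Qa + Ji → Zu (k = 0.0211 L mol⁻¹ min⁻¹, Ea = 62.0 kJ mol⁻¹)
    (constants at 25 °C)

The ratio comes to 0.334 in cedar and 0.348 in alder. The temperature programme is one part of cedar's lead, not the whole of it: alder given cedar's programme ends at 46.7 % of Ji instead of 25.2 %, and cedar held at 25 °C throughout ends at 17.9 %. With the heat, cedar's Qa is at 0 % by the end, and reading ten times later changes nothing. Carried to the alder repeat at 50 °C, delta's ratio reckons 36.1 %. That flask, its Qa at 0 %, holds 46.1 % of Ji.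

The numbers in the tables were computed from invented constants, noise included.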